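## Retrosynthetic overview

1. Eudesmane numbering is used (ring A = C1–C5, C10; ring B = C5–C10; C14 = angular methyl; C15 = vinylic methyl; β = face of C14). The ester C–O bond is cut first, giving the axial 6β-alcohol 11 and acetyl-protected p-coumaroyl chloride 13; 11 comes from the trans-fused ketone 10 by hydride attack on the α face.
2. Ring A is cut from ring B at C1–C10 and C4–C5: ketone 8 comes from (S)-piperitone 3 and a pent-3-ynyl Grignard reagent, joined in one flask by copper-catalysed asymmetric conjugate addition (C1–C10) and gold-catalysed 6-endo-dig closure of the enol ether onto the alkyne (C4–C5).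
3. Enabling feature: with C6 as a ketone, ring B is a β-methyl enone (C6=O, C5, C10–C14), and the C3=C4(C15) alkene of ring A lies β,γ to that carbonyl. That alkene is the footprint of a methyl-capped alkyne attacked at C4 by the enol carbon C5.
4. Ring order: ring B is taken intact from (−)-menthone 1 (dehydrogenated to 3) and ring A is closed in the key step. C5 is then corrected to the trans fusion through the dienolate, C6 is set by reduction, and the ester is made last.

Key step: step 4

Remark: commercial (−)-menthone contains some (+)-isomenthone (its C2 epimer). This only gives a separable C7 diastereomer after step 4, because C10 is fixed by the copper catalyst. The imidazolinium salt enantiomer is assumed to be the one whose copper carbene delivers primary alkyl groups to the Re face of C3 of 3-methylcyclohex-2-enones.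

## Route

Step 1
Reactants: 1 (−)-menthone, (2S,5R)-5-methyl-2-(propan-2-yl)cyclohexan-1-one
Product: 2 trimethyl{[(3R,6S)-3-methyl-6-(propan-2-yl)cyclohex-1-en-1-yl]oxy}silane
Conditions: LiN(i-Pr)2, THF, −78 °C; TMSCl, −78 °C → rt
Reagents that add atoms: chlorotrimethylsilane, C[Si](C)(C)Cl
Why: Kinetic deprotonation by the hindered amide takes the CH2 proton rather than the isopropyl-bearing methine, and O-silylation gives the less substituted enol ether with both stereocentres untouched (kinetic silyl enol ether formation).

Step 2
Reactants: 2 trimethyl{[(3R,6S)-3-methyl-6-(propan-2-yl)cyclohex-1-en-1-yl]oxy}silane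
Product: 3 (S)-piperitone, (6S)-3-methyl-6-(propan-2-yl)cyclohex-2-en-1-one
Conditions: Pd(OAc)2 (10 mol%), O2 (1 atm), DMSO, rt
Reagents that add atoms: none
Why: Saegusa–Ito oxidation: the enolate of divalent palladium loses its only β-hydrogen (at the methyl-bearing carbon) to give the conjugated enone, O2 reoxidizes zerovalent palladium, and the near-neutral conditions should leave the isopropyl-bearing centre intact.

Step 3
Reactants: 4 5-bromopent-2-yne
Product: 5 pent-3-yn-1-ylmagnesium bromide (titrated Et2O solution, used directly)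
Conditions: Mg turnings, Et2O, rt
Reagents that add atoms: magnesium, [Mg]
Why: Standard Grignard formation from a primary homopropargylic bromide; the internal alkyne has no acidic hydrogen.

Step 4
Reactants: 3 (S)-piperitone; 5 pent-3-yn-1-ylmagnesium bromide
Product: 8 (5S,7S,10R)-eudesm-3-en-6-one (cis-fused; 5β-H), via bromomagnesium enolate 6 (not isolated), via tert-butyldimethylsilyl enol ether 7 (not isolated)
Conditions: Cu(OTf)2 (3 mol%), chiral C2-symmetric 4,5-diphenylimidazolinium chloride (4 mol%), Et2O, −30 °C; TBSOTf, −30 → 0 °C; pentane, filter, concentrate; [(JohnPhos)Au(NCMe)]SbF6 (3 mol%; JohnPhos = (2-biphenylyl)di-tert-butylphosphine), i-PrOH, CH2Cl2, 0 °C → rt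
Reagents that add atoms: none
Why: Monovalent copper (formed from Cu(OTf)2 and the Grignard reagent, bound to the chiral N-heterocyclic carbene) transfers the pentynyl group to C10 of the enone (bond C1–C10), the magnesium enolate 6 is silylated on oxygen to the regiodefined enol ether 7, and the cationic complex of monovalent gold then activates the alkyne so that the enol carbon C5 attacks the methyl-bearing alkyne carbon C4 anti to gold (bond C4–C5), after which i-PrOH effects protodeauration and takes up the silyl group. The closest known reaction types are the copper-catalysed asymmetric conjugate addition of Grignard reagents to 3-methylcyclohex-2-enones with enolate trapping and the gold-catalysed Conia-ene-type carbocyclization of silyl enol ethers onto alkynes; ring B is untouched and ring A closes in the 6-endo-dig mode. C10 is set by the catalyst, which must deliver the chain to the Re face of C3 of the enone (anti to the isopropyl group) against the weak 1,4-bias of the substrate, and C7 is carried over unchanged from 3. C5 is set by the geometry of the closure: allylic 1,2-strain with the silyloxy group places the isopropyl group, and with it the trans-disposed pentynyl arm, pseudoaxial, so the arm should reach C5 on its own face and give the cis-fused 5β-H ketone. The step needs 1,4- over 1,2-addition (copper catalysis), a single enol ether regioisomer (fixed by the conjugate addition itself) and 6-endo over 5-exo closure, which the bulky biarylphosphine on gold and the methyl cap on the alkyne (no Markovnikov bias toward the inner carbon) are expected to secure.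

Step 5
Reactants: 8 (5S,7S,10R)-eudesm-3-en-6-one
Product: 10 (5R,7S,10R)-eudesm-3-en-6-one (trans-fused; 5α-H), via potassium dienolate 9 (not isolated)
Conditions: KN(SiMe3)2, THF, −78 °C; AcOH, −78 °C → rt
Reagents that add atoms: none
Why: The base removes the doubly activated C5–H to give the planar dienolate 9, which should be protonated kinetically at the α-carbon C5 from the α face, anti to the axial C10 methyl group, giving the trans-fused β,γ-unsaturated ketone (deconjugative kinetic protonation of an extended enolate); any trans epimer already present in 8 passes through the same dienolate.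

Step 6
Reactants: 10 (5R,7S,10R)-eudesm-3-en-6-one
Product: 11 (5R,6R,7S,10R)-eudesm-3-en-6-ol (6β-OH, axial)
Conditions: LiAlH4, Et2O, −78 → 0 °C; aq. NaOH work-up
Reagents that add atoms: none
Why: Hydride should add to the α face of the C6 carbonyl (equatorial attack) because the axial β approach is blocked by the 1,3-diaxial C10 methyl group, as in the reduction of 6-oxo-5α-steroids, giving the axial 6β-alcohol and locking C5 against further epimerization.

Step 7
Reactants: 12 (E)-3-(4-acetoxyphenyl)prop-2-enoic acid
Product: 13 (E)-3-(4-acetoxyphenyl)prop-2-enoyl chloride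
Conditions: (COCl)2, DMF (cat.), CH2Cl2, 0 °C → rt
Reagents that add atoms: oxalyl chloride, ClC(=O)C(=O)Cl
Why: Vilsmeier-type activation by catalytic DMF converts the acid into the acid chloride without touching the aryl acetate or the (E)-alkene.

Step 8
Reactants: 11 (5R,6R,7S,10R)-eudesm-3-en-6-ol; 13 (E)-3-(4-acetoxyphenyl)prop-2-enoyl chloride
Product: 14 (5R,6R,7S,10R)-eudesm-3-en-6-yl (E)-3-(4-acetoxyphenyl)prop-2-enoate
Conditions: DMAP (0.5 equiv), Et3N, CH2Cl2, 0 → 40 °C
Reagents that add atoms: none
Why: DMAP-catalysed acylation through the N-acylpyridinium salt should esterify the hindered axial alcohol with retention at C6, the ring alkene and the aryl acetate being inert.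

Step 9
Reactants: 14 (5R,6R,7S,10R)-eudesm-3-en-6-yl (E)-3-(4-acetoxyphenyl)prop-2-enoate
Product: 15 (5R,6R,7S,10R)-eudesm-3-en-6-yl (E)-3-(4-hydroxyphenyl)prop-2-enoate (target)
Conditions: K2CO3 (0.2 equiv), MeOH, 0 °C
Reagents that add atoms: none
Why: The aryl acetate undergoes methanolysis far faster than the hindered secondary cinnamate, so only the phenol should be released (chemoselective transesterification).

## Compound list

1 | (−)-menthone, (2S,5R)-5-methyl-2-(propan-2-yl)cyclohexan-1-one | C[C@H]1CC(=O)[C@H](C(C)C)CC1 | starting material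
2 | trimethyl{[(3R,6S)-3-methyl-6-(propan-2-yl)cyclohex-1-en-1-yl]oxy}silane | C[C@H]1C=C(O[Si](C)(C)C)[C@H](C(C)C)CC1 | intermediate
3 | (S)-piperitone, (6S)-3-methyl-6-(propan-2-yl)cyclohex-2-en-1-one | CC1=CC(=O)[C@H](C(C)C)CC1 | intermediate
4 | 5-bromopent-2-yne | CC#CCCBr | starting material
5 | pent-3-yn-1-ylmagnesium bromide | CC#CCC[Mg]Br | intermediate
6 | bromomagnesium (3S,6S)-3-methyl-3-(pent-3-yn-1-yl)-6-(propan-2-yl)cyclohex-1-en-1-olate | CC#CCC[C@]1(C)CC[C@@H](C(C)C)C(O[Mg]Br)=C1 | intermediate
7 | tert-butyldimethyl{[(3S,6S)-3-methyl-3-(pent-3-yn-1-yl)-6-(propan-2-yl)cyclohex-1-en-1-yl]oxy}silane | CC#CCC[C@]1(C)CC[C@@H](C(C)C)C(O[Si](C)(C)C(C)(C)C)=C1 | intermediate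
8 | (5S,7S,10R)-eudesm-3-en-6-one, (2S,4aR,8aS)-4a,8-dimethyl-2-(propan-2-yl)-3,4,4a,5,6,8a-hexahydronaphthalen-1(2H)-one, cis-fused | CC1=CCC[C@]2(C)CC[C@@H](C(C)C)C(=O)[C@H]12 | intermediate
9 | potassium (2S,4aR)-4a,8-dimethyl-2-(propan-2-yl)-2,3,4,4a,5,6-hexahydronaphthalen-1-olate | CC1=CCC[C@]2(C)CC[C@@H](C(C)C)C([O-])=C12.[K+] | intermediate
10 | (5R,7S,10R)-eudesm-3-en-6-one, (2S,4aR,8aR)-4a,8-dimethyl-2-(propan-2-yl)-3,4,4a,5,6,8a-hexahydronaphthalen-1(2H)-one, trans-fused | CC1=CCC[C@]2(C)CC[C@@H](C(C)C)C(=O)[C@@H]12 | intermediate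
11 | (5R,6R,7S,10R)-eudesm-3-en-6-ol, (1R,2S,4aR,8aR)-4a,8-dimethyl-2-(propan-2-yl)-1,2,3,4,4a,5,6,8a-octahydronaphthalen-1-ol | CC1=CCC[C@]2(C)CC[C@@H](C(C)C)[C@@H](O)[C@@H]12 | intermediate
12 | (E)-3-(4-acetoxyphenyl)prop-2-enoic acid | CC(=O)Oc1ccc(/C=C/C(=O)O)cc1 | starting material
13 | (E)-3-(4-acetoxyphenyl)prop-2-enoyl chloride | CC(=O)Oc1ccc(/C=C/C(=O)Cl)cc1 | intermediate
14 | (1R,2S,4aR,8aR)-4a,8-dimethyl-2-(propan-2-yl)-1,2,3,4,4a,5,6,8a-octahydronaphthalen-1-yl (E)-3-(4-acetoxyphenyl)prop-2-enoate | CC1=CCC[C@]2(C)CC[C@@H](C(C)C)[C@@H](OC(=O)/C=C/c3ccc(OC(C)=O)cc3)[C@@H]12 | intermediate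
15 | (1R,2S,4aR,8aR)-4a,8-dimethyl-2-(propan-2-yl)-1,2,3,4,4a,5,6,8a-octahydronaphthalen-1-yl (E)-3-(4-hydroxyphenyl)prop-2-enoate | CC1=CCC[C@]2(C)CC[C@@H](C(C)C)[C@@H](OC(=O)/C=C/c3ccc(O)cc3)[C@@H]12 | target

## Step count and risks

Total step count: 9 (including the Grignard preparation, step 3, and the acid chloride preparation, step 7).
Longest linear sequence: 7 steps (1, 2, 4, 5, 6, 8, 9).

Steps most likely to fail:

Step 4. The gold closure may go 5-exo instead of 6-endo, or the catalyst may fail to override the substrate bias at C10. The fallback sets out from 3 and comes back at 10. Compound 3 is treated under the same copper catalysis with the Grignard reagent from commercial 2-(3-chloropropyl)-2-methyl-1,3-dioxolane to give the ketal ketone (3R,6S)-3-methyl-3-[3-(2-methyl-1,3-dioxolan-2-yl)propyl]-6-(propan-2-yl)cyclohexan-1-one F1. Aqueous HCl in THF at reflux then removes the ketal and closes ring A by intramolecular aldol condensation of C5 onto the C4 ketone, while C7 equilibrates to the equatorial isopropyl epimer, giving (7S,10R)-eudesm-4-en-6-one F2. KOt-Bu in t-BuOH forms the extended dienolate, and an AcOH quench protonates C5 to give 10.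

Step 5. The quench may protonate the γ-carbon C3, moving the alkene into conjugation, or may show poor facial selectivity at C5. The fallback sets out from 8 and comes back at 11. The dienolate 9 is O-acylated with Ac2O to the dienyl acetate (2S,4aR)-4a,8-dimethyl-2-(propan-2-yl)-2,3,4,4a,5,6-hexahydronaphthalen-1-yl acetate F3. NaBH4 in EtOH/THF at 0 °C cleaves the enol ester, the freed dienol is protonated at C5, and the β,γ-unsaturated ketone is reduced as it forms, so it has no lifetime in which to conjugate; this gives 11 directly.

Step 8. Acylation of the axial alcohol, shielded by the 1,3-diaxial C14 methyl group, may not take place with the bulky cinnamoyl chloride. The fallback sets out from 11 and comes back at 14. Compound 11 is esterified with the small diethylphosphonoacetic acid (DCC, DMAP, CH2Cl2) to (5R,6R,7S,10R)-eudesm-3-en-6-yl 2-(diethoxyphosphoryl)acetate F4. A Horner–Wadsworth–Emmons reaction with 4-acetoxybenzaldehyde (LiCl, i-Pr2NEt, MeCN) then builds the (E)-cinnamate on the ester and gives 14.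

Further compounds
F1 | step 4 | (3R,6S)-3-methyl-3-[3-(2-methyl-1,3-dioxolan-2-yl)propyl]-6-(propan-2-yl)cyclohexan-1-one | CC1(CCC[C@]2(C)CC[C@@H](C(C)C)C(=O)C2)OCCO1
F2 | step 4 | (7S,10R)-eudesm-4-en-6-one, (2S,4aR)-4a,8-dimethyl-2-(propan-2-yl)-3,4,4a,5,6,7-hexahydronaphthalen-1(2H)-one | CC1=C2C(=O)[C@H](C(C)C)CC[C@@]2(C)CCC1
F3 | step 5 | (2S,4aR)-4a,8-dimethyl-2-(propan-2-yl)-2,3,4,4a,5,6-hexahydronaphthalen-1-yl acetate | CC1=CCC[C@]2(C)CC[C@@H](C(C)C)C(OC(C)=O)=C12
F4 | step 8 | (5R,6R,7S,10R)-eudesm-3-en-6-yl 2-(diethoxyphosphoryl)acetate | CC1=CCC[C@]2(C)CC[C@@H](C(C)C)[C@@H](OC(=O)CP(=O)(OCC)OCC)[C@@H]12
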